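The flavanone's ring C is opened at C2–C3 and O1–C8a, so that the formyl carbon and oxygen of a ring B aldehyde become C2 and O1. The feature exploited is the C4 ketone ortho to C8a on ring A: in a 2-fluoroaryl silyl enol ether, C3=C4–C4a=C8a(F) is a masked diene. In one pot, a catalytic enantioselective Mukaiyama aldol sets C2, and fluoride then triggers desilylation and intramolecular SNAr, closing the pyranone and releasing only Me3SiF. The precursors are a fluorinated, prenylated enol silane (from 5-fluororesorcinol) and a prenylated chromene aldehyde (from 3,4-dihydroxybenzaldehyde by a tandem Claisen cascade); MOM removal ends the route.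

Key step: step 10

Remark (assumption on the chemistry): the acyloxyborane from (2R,3R)-tartaric acid is taken to direct silyl enol ethers to the Re face of aryl aldehydes, so the (2S,3S) catalyst is specified for the Si-face addition that gives (S) at C2.
Remark: tert-butyl 2-methylbut-3-en-2-yl carbonate (19) is treated as a catalogue reagent.

Step 1
Reactants: 1 5-fluorobenzene-1,3-diol; 2 chloromethyl methyl ether
Product: 3 1-fluoro-3,5-bis(methoxymethoxy)benzene
Conditions: NaH (2.4 equiv), DMF, 0 °C; MOMCl (2.4 equiv), 0 °C to rt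
Reagents that add atoms: chloromethyl methyl ether, COCCl
Why: Williamson-type O-alkylation of both phenoxides gives MOM ethers that tolerate the organolithium, Lewis acid and fluoride steps and leave under mild acid.

Step 2
Reactants: 3 1-fluoro-3,5-bis(methoxymethoxy)benzene; 4 N-bromosuccinimide
Product: 5 2,4-dibromo-3-fluoro-1,5-bis(methoxymethoxy)benzene
Conditions: NBS (2.1 equiv), MeCN, 0 °C to rt
Reagents that add atoms: N-bromosuccinimide, O=C1CCC(=O)N1Br
Why: Electrophilic aromatic bromination should take the two equivalent positions flanked by F and OMOM (ortho to one alkoxy group, para to the other) rather than the hindered position between the two OMOM groups, as in the 4,6-dibromination of 1,3-dialkoxybenzenes, giving a symmetric dibromide.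

Step 3
Reactants: 5 2,4-dibromo-3-fluoro-1,5-bis(methoxymethoxy)benzene; 6 1-bromo-3-methylbut-2-ene (prenyl bromide)
Product: 8 1-bromo-2-fluoro-4,6-bis(methoxymethoxy)-3-(3-methylbut-2-en-1-yl)benzene, via aryllithium 7 (not isolated)
Conditions: n-BuLi (1.0 equiv), THF, −78 °C; CuBr·SMe2 (10 mol %), prenyl bromide (1.3 equiv), −78 to −30 °C
Reagents that add atoms: 1-bromo-3-methylbut-2-ene, CC(C)=CCBr
Why: Bromine–lithium exchange of one of two equivalent bromines followed by copper-catalysed SN2 allylation at the primary carbon of prenyl bromide should give the linear prenyl arene, the low temperature preventing loss of LiF to an aryne.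

Step 4
Reactants: 8 1-bromo-2-fluoro-4,6-bis(methoxymethoxy)-3-(3-methylbut-2-en-1-yl)benzene; 9 N-methoxy-N-methylacetamide
Product: 12 1-[2-fluoro-4,6-bis(methoxymethoxy)-3-(3-methylbut-2-en-1-yl)phenyl]ethan-1-one, via aryllithium 10 (not isolated), via lithium hemiaminal 11 (not isolated)
Conditions: n-BuLi (1.05 equiv), THF, −78 °C; MeC(O)N(OMe)Me (1.5 equiv), −78 to 0 °C; H2O
Reagents that add atoms: N-methoxy-N-methylacetamide, CC(=O)N(C)OC
Why: Bromine–lithium exchange and Weinreb ketone synthesis, in which the chelated tetrahedral adduct blocks over-addition and collapses to the methyl ketone on work-up.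

Step 5
Reactants: 12 1-[2-fluoro-4,6-bis(methoxymethoxy)-3-(3-methylbut-2-en-1-yl)phenyl]ethan-1-one; 13 chlorotrimethylsilane
Product: 15 {[1-(2-fluoro-4,6-bis(methoxymethoxy)-3-(3-methylbut-2-en-1-yl)phenyl)ethenyl]oxy}trimethylsilane, via lithium enolate 14 (not isolated)
Conditions: LiN(i-Pr)2 (1.1 equiv), THF, −78 °C; Me3SiCl (1.3 equiv), −78 to 0 °C; pentane, filtration, used crude
Reagents that add atoms: chlorotrimethylsilane, C[Si](C)(C)Cl
Why: Kinetic enolisation of the only enolisable position and O-silylation of the lithium enolate (silyl enol ether formation).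

Step 6
Reactants: 16 3,4-dihydroxybenzaldehyde; 17 3-chloro-3-methylbut-1-yne
Product: 18 3-hydroxy-4-[(2-methylbut-3-yn-2-yl)oxy]benzaldehyde
Conditions: CuCl2·2H2O (0.5 mol %), DBU (1.1 equiv), MeCN, 0 °C
Reagents that add atoms: 3-chloro-3-methylbut-1-yne, CC(C)(Cl)C#C
Why: Copper-catalysed propargylic substitution by phenoxide should occur at O4, because the 4-OH para to the formyl group is the more acidic and is the one ionised by one equivalent of base.

Step 7
Reactants: 18 3-hydroxy-4-[(2-methylbut-3-yn-2-yl)oxy]benzaldehyde; 19 tert-butyl 2-methylbut-3-en-2-yl carbonate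
Product: 20 3-[(2-methylbut-3-en-2-yl)oxy]-4-[(2-methylbut-3-yn-2-yl)oxy]benzaldehyde
Conditions: Pd(PPh3)4 (2 mol %), THF, 0 °C
Reagents that add atoms: tert-butyl 2-methylbut-3-en-2-yl carbonate, CC(C)(C)OC(=O)OC(C)(C)C=C
Why: Tsuji–Trost O-allylation in which decarboxylative ionisation gives the 1,1-dimethyl-π-allylpalladium species and the phenoxide attacks its more substituted terminus under kinetic control at low temperature, giving the tertiary allyl ether.

Step 8
Reactants: 20 3-[(2-methylbut-3-en-2-yl)oxy]-4-[(2-methylbut-3-yn-2-yl)oxy]benzaldehyde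
Product: 22 8-hydroxy-2,2-dimethyl-7-(3-methylbut-2-en-1-yl)-2H-chromene-6-carbaldehyde, via prenylphenol 21 (not isolated)
Conditions: PhNEt2, 120 °C, then 190 °C
Reagents that add atoms: none
Why: Tandem aromatic Claisen rearrangements: the tertiary allyl ether shifts [3,3] to the only free ortho position of O3 to give the linear prenyl group and phenol 21, and at the higher temperature the propargyl ether shifts [3,3] to the only free ortho position of O4, followed by 1,5-hydrogen shift and oxa-6π electrocyclisation to the 2,2-dimethyl-2H-chromene.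

Step 9
Reactants: 22 8-hydroxy-2,2-dimethyl-7-(3-methylbut-2-en-1-yl)-2H-chromene-6-carbaldehyde; 2 chloromethyl methyl ether
Product: 23 8-(methoxymethoxy)-2,2-dimethyl-7-(3-methylbut-2-en-1-yl)-2H-chromene-6-carbaldehyde
Conditions: NaH (1.3 equiv), DMF, 0 °C; MOMCl (1.3 equiv), 0 °C to rt
Reagents that add atoms: chloromethyl methyl ether, COCCl
Why: Williamson-type O-alkylation of the hindered phenoxide masks the acidic ring B phenol, which would otherwise quench the enol silane and the alkoxide of the key step.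

Step 10
Reactants: 15 {[1-(2-fluoro-4,6-bis(methoxymethoxy)-3-(3-methylbut-2-en-1-yl)phenyl)ethenyl]oxy}trimethylsilane (1.2 equiv); 23 8-(methoxymethoxy)-2,2-dimethyl-7-(3-methylbut-2-en-1-yl)-2H-chromene-6-carbaldehyde
Product: 26 (2S)-5,7-bis(methoxymethoxy)-2-[8-(methoxymethoxy)-2,2-dimethyl-7-(3-methylbut-2-en-1-yl)-2H-chromen-6-yl]-8-(3-methylbut-2-en-1-yl)-2,3-dihydro-4H-chromen-4-one, via silyl aldol 24 (not isolated), via ammonium aldolate 25 (not isolated)
Conditions: acyloxyborane catalyst from (2S,3S)-2-O-(2,6-diisopropoxybenzoyl)tartaric acid and 3,5-(CF3)2C6H3B(OH)2 (20 mol %), EtCN, −78 °C; then Bu4NF (1.0 equiv, THF), −78 to −20 °C; pH 7 buffer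
Reagents that add atoms: none
Why: The chiral acyloxyborane binds the formyl group of 23 and the enol silane 15 adds to its Si face through an open transition state, with turnover by silyl transfer, to give the (S)-β-silyloxy ketone 24 (C2–C3 bond); fluoride then removes the silyl group and the alkoxide 25 attacks the fluorine-bearing C8a ortho to the ketone, expelling fluoride from an anionic σ-adduct (O1–C8a bond), so fluoride is returned and Me3SiF is the only by-product. The closest known reaction types are the chiral boron Lewis acid-catalysed Mukaiyama aldol of aryl methyl ketone enol silanes with aryl aldehydes and the alkoxide SNAr cyclisation of 2-fluoroaryl β-hydroxy ketones to chroman-4-ones. The pyranone ring C closes by 6-exo attack of oxygen on the aromatic carbon (addition–elimination), so the sequence is overall a formal [4+2] annulation of the aldehyde C=O with a diene whose terminal leaving group is fluoride. C2 is set in the aldol step by the catalyst (Si-face attack gives S) and is untouched in the ring closure, which forms the bond at oxygen with retention. The step needs aldol addition to outrun ene-type attack of the ortho-prenyl alkene on the activated formyl group, which the far greater nucleophilicity of the enol silane at −78 °C should secure. It also needs SNAr to outrun retro-aldol and β-elimination, which the naked ammonium alkoxide, the ortho ketone, the two meta alkoxy groups and the low temperature favour, and regiochemistry is fixed because ring A carries a single leaving group.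

Step 11
Reactants: 26 (2S)-5,7-bis(methoxymethoxy)-2-[8-(methoxymethoxy)-2,2-dimethyl-7-(3-methylbut-2-en-1-yl)-2H-chromen-6-yl]-8-(3-methylbut-2-en-1-yl)-2,3-dihydro-4H-chromen-4-one
Product: 27 (2S)-5,7-dihydroxy-2-[8-hydroxy-2,2-dimethyl-7-(3-methylbut-2-en-1-yl)-2H-chromen-6-yl]-8-(3-methylbut-2-en-1-yl)-2,3-dihydro-4H-chromen-4-one (CNP0328260.1)
Conditions: HCl (3 M aq.), MeOH, 45 °C
Reagents that add atoms: none
Why: Acid-catalysed solvolysis of the three aryl MOM acetals, a deprotection customary for prenylated flavanones, should free the phenols without the basic conditions that open ring C and racemise C2.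

Compound list
1 | 5-fluorobenzene-1,3-diol | Oc1cc(O)cc(F)c1 | starting material
2 | chloromethyl methyl ether | COCCl | starting material
3 | 1-fluoro-3,5-bis(methoxymethoxy)benzene | COCOc1cc(F)cc(OCOC)c1 | intermediate
4 | N-bromosuccinimide | O=C1CCC(=O)N1Br | starting material
5 | 2,4-dibromo-3-fluoro-1,5-bis(methoxymethoxy)benzene | COCOc1cc(OCOC)c(Br)c(F)c1Br | intermediate
6 | 1-bromo-3-methylbut-2-ene | CC(C)=CCBr | starting material
7 | [3-bromo-2-fluoro-4,6-bis(methoxymethoxy)phenyl]lithium | [Li]c1c(F)c(Br)c(OCOC)cc1OCOC | intermediate (not isolated)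
8 | 1-bromo-2-fluoro-4,6-bis(methoxymethoxy)-3-(3-methylbut-2-en-1-yl)benzene | COCOc1cc(OCOC)c(CC=C(C)C)c(F)c1Br | intermediate
9 | N-methoxy-N-methylacetamide | CC(=O)N(C)OC | starting material
10 | [2-fluoro-4,6-bis(methoxymethoxy)-3-(3-methylbut-2-en-1-yl)phenyl]lithium | [Li]c1c(F)c(CC=C(C)C)c(OCOC)cc1OCOC | intermediate (not isolated)
11 | lithium 1-[2-fluoro-4,6-bis(methoxymethoxy)-3-(3-methylbut-2-en-1-yl)phenyl]-1-[methoxy(methyl)amino]ethan-1-olate | CC(O[Li])(N(C)OC)c1c(F)c(CC=C(C)C)c(OCOC)cc1OCOC | intermediate (not isolated)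
12 | 1-[2-fluoro-4,6-bis(methoxymethoxy)-3-(3-methylbut-2-en-1-yl)phenyl]ethan-1-one | CC(=O)c1c(F)c(CC=C(C)C)c(OCOC)cc1OCOC | intermediate
13 | chlorotrimethylsilane | C[Si](C)(C)Cl | starting material
14 | lithium 1-[2-fluoro-4,6-bis(methoxymethoxy)-3-(3-methylbut-2-en-1-yl)phenyl]ethen-1-olate | C=C(O[Li])c1c(F)c(CC=C(C)C)c(OCOC)cc1OCOC | intermediate (not isolated)
15 | {[1-(2-fluoro-4,6-bis(methoxymethoxy)-3-(3-methylbut-2-en-1-yl)phenyl)ethenyl]oxy}trimethylsilane | C=C(O[Si](C)(C)C)c1c(F)c(CC=C(C)C)c(OCOC)cc1OCOC | intermediate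
16 | 3,4-dihydroxybenzaldehyde | O=Cc1ccc(O)c(O)c1 | starting material
17 | 3-chloro-3-methylbut-1-yne | CC(C)(Cl)C#C | starting material
18 | 3-hydroxy-4-[(2-methylbut-3-yn-2-yl)oxy]benzaldehyde | O=Cc1ccc(OC(C)(C)C#C)c(O)c1 | intermediate
19 | tert-butyl 2-methylbut-3-en-2-yl carbonate | CC(C)(C)OC(=O)OC(C)(C)C=C | starting material
20 | 3-[(2-methylbut-3-en-2-yl)oxy]-4-[(2-methylbut-3-yn-2-yl)oxy]benzaldehyde | O=Cc1ccc(OC(C)(C)C#C)c(OC(C)(C)C=C)c1 | intermediate
21 | 3-hydroxy-2-(3-methylbut-2-en-1-yl)-4-[(2-methylbut-3-yn-2-yl)oxy]benzaldehyde | CC(C)=CCc1c(C=O)ccc(OC(C)(C)C#C)c1O | intermediate (not isolated)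
22 | 8-hydroxy-2,2-dimethyl-7-(3-methylbut-2-en-1-yl)-2H-chromene-6-carbaldehyde | CC(C)=CCc1c(C=O)cc2c(c1O)OC(C)(C)C=C2 | intermediate
23 | 8-(methoxymethoxy)-2,2-dimethyl-7-(3-methylbut-2-en-1-yl)-2H-chromene-6-carbaldehyde | CC(C)=CCc1c(C=O)cc2c(c1OCOC)OC(C)(C)C=C2 | intermediate
24 | (3S)-1-[2-fluoro-4,6-bis(methoxymethoxy)-3-(3-methylbut-2-en-1-yl)phenyl]-3-[8-(methoxymethoxy)-2,2-dimethyl-7-(3-methylbut-2-en-1-yl)-2H-chromen-6-yl]-3-[(trimethylsilyl)oxy]propan-1-one | CC(C)=CCc1c([C@@H](O[Si](C)(C)C)CC(=O)c3c(OCOC)cc(OCOC)c(CC=C(C)C)c3F)cc2c(c1OCOC)OC(C)(C)C=C2 | intermediate (not isolated)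
25 | tetrabutylammonium (1S)-3-[2-fluoro-4,6-bis(methoxymethoxy)-3-(3-methylbut-2-en-1-yl)phenyl]-1-[8-(methoxymethoxy)-2,2-dimethyl-7-(3-methylbut-2-en-1-yl)-2H-chromen-6-yl]-3-oxopropan-1-olate | CC(C)=CCc1c([C@@H]([O-])CC(=O)c3c(OCOC)cc(OCOC)c(CC=C(C)C)c3F)cc2c(c1OCOC)OC(C)(C)C=C2.CCCC[N+](CCCC)(CCCC)CCCC | intermediate (not isolated)
26 | (2S)-5,7-bis(methoxymethoxy)-2-[8-(methoxymethoxy)-2,2-dimethyl-7-(3-methylbut-2-en-1-yl)-2H-chromen-6-yl]-8-(3-methylbut-2-en-1-yl)-2,3-dihydro-4H-chromen-4-one | CC(C)=CCc1c([C@@H]2CC(=O)c3c(OCOC)cc(OCOC)c(CC=C(C)C)c3O2)cc2c(c1OCOC)OC(C)(C)C=C2 | intermediate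
27 | (2S)-5,7-dihydroxy-2-[8-hydroxy-2,2-dimethyl-7-(3-methylbut-2-en-1-yl)-2H-chromen-6-yl]-8-(3-methylbut-2-en-1-yl)-2,3-dihydro-4H-chromen-4-one | CC(C)=CCc1c([C@@H]2CC(=O)c3c(O)cc(O)c(CC=C(C)C)c3O2)cc2c(c1O)OC(C)(C)C=C2 | target

Total step count: 11. Longest linear sequence: 7 steps (steps 1 to 5, 10 and 11); the aldehyde branch (steps 6 to 9, then 10 and 11) is 6 steps.

Steps most likely to fail

Step 10. Facial discrimination on the ortho-substituted, electron-rich aldehyde may be insufficient. Retro-aldol of the free aldolate before ring closure, or base-induced opening of ring C once formed, would erode the enantiopurity. Ene-type cyclisation of the activated formyl group onto the ortho-prenyl alkene may compete. The fallback sets out from 15 and 23 and comes back at 26, making the two bonds in separate operations. A Mukaiyama aldol under SiCl4 (1.5 equiv) activated by the pentane-1,5-diyl-linked bisphosphoramide of N,N'-dimethyl-1,1'-binaphthyl-2,2'-diamine (5 mol %, the enantiomer that gives Si-face addition), with i-Pr2NEt (10 mol %) in CH2Cl2 at −78 °C and aqueous KF/NaHCO3 work-up, should give the free aldol (3S)-1-[2-fluoro-4,6-bis(methoxymethoxy)-3-(3-methylbut-2-en-1-yl)phenyl]-3-hydroxy-3-[8-(methoxymethoxy)-2,2-dimethyl-7-(3-methylbut-2-en-1-yl)-2H-chromen-6-yl]propan-1-one F1. Its enantiopurity can be checked and raised by crystallisation before ring closure. Cs2CO3 in DMF at 0 °C to rt should then close ring C by intramolecular SNAr to give 26.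

Step 8. At 190 °C the tertiary allyl ether may lose isoprene before it rearranges, and the prenylphenol formed first may isomerise further while the propargyl ether is still reacting. The fallback sets out from 18 and comes back at 22, building the chromene first and running the allyl Claisen rearrangement at low temperature. Heating 18 in PhNEt2 at 190 °C should give 8-hydroxy-2,2-dimethyl-2H-chromene-6-carbaldehyde F2. Tsuji–Trost etherification with 19 and Pd(PPh3)4 in THF at 0 °C should give 2,2-dimethyl-8-[(2-methylbut-3-en-2-yl)oxy]-2H-chromene-6-carbaldehyde F3. A Claisen rearrangement of F3 in toluene at 110 °C should then deliver 22, since C7 is the only free ortho position.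

Step 11. Under protic acid the phenols may add to the neighbouring prenyl alkenes (chroman formation), and the benzylic C2–O1 bond, assisted by the para oxygen of ring B, may ionise and racemise C2. The fallback sets out from 26 and comes back at 27, replacing solvolysis by acetal-to-silyl ether exchange. Et3SiOTf and 2,2'-bipyridyl in CH2Cl2 at 0 °C should convert the three aryl MOM ethers into (2S)-2-[2,2-dimethyl-7-(3-methylbut-2-en-1-yl)-8-[(triethylsilyl)oxy]-2H-chromen-6-yl]-8-(3-methylbut-2-en-1-yl)-5,7-bis[(triethylsilyl)oxy]-2,3-dihydro-4H-chromen-4-one F4. Et3N·3HF in THF at 0 °C should then release 27 under weakly acidic, non-basic conditions.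

Further compounds
F1 | step 10 | (3S)-1-[2-fluoro-4,6-bis(methoxymethoxy)-3-(3-methylbut-2-en-1-yl)phenyl]-3-hydroxy-3-[8-(methoxymethoxy)-2,2-dimethyl-7-(3-methylbut-2-en-1-yl)-2H-chromen-6-yl]propan-1-one | CC(C)=CCc1c([C@@H](O)CC(=O)c3c(OCOC)cc(OCOC)c(CC=C(C)C)c3F)cc2c(c1OCOC)OC(C)(C)C=C2
F2 | step 8 | 8-hydroxy-2,2-dimethyl-2H-chromene-6-carbaldehyde | CC1(C)C=Cc2cc(C=O)cc(O)c2O1
F3 | step 8 | 2,2-dimethyl-8-[(2-methylbut-3-en-2-yl)oxy]-2H-chromene-6-carbaldehyde | CC1(C)C=Cc2cc(C=O)cc(OC(C)(C)C=C)c2O1
F4 | step 11 | (2S)-2-[2,2-dimethyl-7-(3-methylbut-2-en-1-yl)-8-[(triethylsilyl)oxy]-2H-chromen-6-yl]-8-(3-methylbut-2-en-1-yl)-5,7-bis[(triethylsilyl)oxy]-2,3-dihydro-4H-chromen-4-one | CC(C)=CCc1c([C@@H]2CC(=O)c3c(O[Si](CC)(CC)CC)cc(O[Si](CC)(CC)CC)c(CC=C(C)C)c3O2)cc2c(c1O[Si](CC)(CC)CC)OC(C)(C)C=C2
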